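## Retrosynthetic overview

1. Target 17 ← removal of the silyl and benzyl groups from ketone 15; the C4 aroyl group ← aldehyde 11 + arylmagnesium 13, then oxidation; the CHO ← ozonolysis of a C4 vinyl group; C3–CH2OH ← ester.
2. Monoester 7 ← geminal diester 5 by dealkoxycarbonylation and base equilibration of C3.
3. 5 ← Pd-catalysed (3+2) cycloaddition of arylidene malonate 3 (from 1 + 2) with racemic 2-vinyloxirane 4; it forms O1–C2 and C3–C4 and closes the oxolane, the only ring built in the route.
4. Feature used: in the oxolane O1–C2(aryl)–C3(CH2OH)–C4(aroyl)–C5H2, the O1–C5–C4 unit with its acyl-level carbon comes from butadiene monoxide (vinyl = latent aroyl carbonyl carbon), and C2–C3 is the C=C of an arylidene malonate (geminal diester = latent CH2OH).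
5. Stereochemistry: C2 is fixed for good in the key step; C3 (as ester) and C4 (α to carbonyl) sit in the thermodynamically preferred all-trans array, so no separate C4 epimerisation step is planned.

Key step: step 2

Remarks:
- Which antipode of the chiral ligand delivers (2R,4S)-5 cannot be derived with certainty for this substrate. The first run shows the sense, and whichever antipode gives the drawn enantiomer is used.
- 2-(Benzyloxy)-4-bromo-1-methoxybenzene 12 is taken as a purchased material (otherwise one benzylation from 5-bromo-2-methoxyphenol).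

## Route

Step 1
Reactants: 1 3-(benzyloxy)-4-methoxybenzaldehyde; 2 dimethyl malonate
Product: 3 dimethyl 2-[3-(benzyloxy)-4-methoxybenzylidene]malonate
Conditions: piperidine (cat.), AcOH (cat.), toluene, reflux, Dean–Stark
Reagents that add atoms: none
Why: Knoevenagel condensation of a non-enolisable aryl aldehyde with a malonate, driven by azeotropic removal of water; the geminal diester is symmetrical, so no alkene geometry arises.

Step 2
Reactants: 3 dimethyl 2-[3-(benzyloxy)-4-methoxybenzylidene]malonate; 4 racemic 2-vinyloxirane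
Product: 5 dimethyl (2R,4S)-2-[3-(benzyloxy)-4-methoxyphenyl]-4-ethenyloxolane-3,3-dicarboxylate (aryl and vinyl cis)
Conditions: Pd2(dba)3·CHCl3 (2.5 mol %), trans-N,N'-cyclohexane-1,2-diylbis[2-(diphenylphosphino)benzamide] (7.5 mol %; the antipode that furnishes (2R,4S)-5), THF, 0 °C to rt, slow addition of 4; chromatographic removal of the 2,4-trans isomer
Reagents that add atoms: none
Why: Pd(0) opens racemic 4 to the zwitterionic alkoxide/π-allylpalladium complex, whose diastereomeric forms interconvert by π–σ–π at the unsubstituted terminus, so both enantiomers of 4 drain through the ligand-matched complex (dynamic kinetic asymmetric transformation). The alkoxide adds reversibly to the β-carbon of 3 (oxa-Michael, O1–C2) and the malonate anion so formed attacks the adjacent allyl terminus anti to palladium (C3–C4); the closest known reaction type is the Pd-catalysed (3+2) cycloaddition of vinyl epoxides with enones, nitroalkenes and doubly activated alkenes, and 3 is roughly comparable to an enone in Michael reactivity. The oxolane closes by a 5-exo allylic alkylation; attack at the CH2 terminus would require a 7-endo closure and is not expected. C4 is set by the ligand, which fixes the allyl face open to the malonate, and C2 is set relative to C4 in the same ring closure, where the reversible oxa-Michael step lets the adduct with aryl and allyl unit both pseudo-equatorial (2,4-cis) cyclise preferentially. The step needs absolute control at C2, because C3 and C4 can be adjusted thermodynamically later and C2 cannot; the 2,4-trans isomer (same C4, opposite C2) would end as the enantiomer of the target and is therefore separated here.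

Step 3
Reactants: 5 dimethyl (2R,4S)-2-[3-(benzyloxy)-4-methoxyphenyl]-4-ethenyloxolane-3,3-dicarboxylate
Product: 6 methyl (2S,4S)-2-[3-(benzyloxy)-4-methoxyphenyl]-4-ethenyloxolane-3-carboxylate (mixture of C3 epimers)
Conditions: LiCl, H2O, DMSO, 150 °C
Reagents that add atoms: none
Why: Krapcho dealkoxycarbonylation (chloride demethylates one ester, the carboxylate loses CO2, water protonates the ester enolate); C2 and C4 carry no acidic hydrogen, and ring opening by β-elimination of O1 is disfavoured because the C2–O1 bond lies in the ring plane, orthogonal to the exocyclic enolate π-system.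

Step 4
Reactants: 6 methyl (2S,4S)-2-[3-(benzyloxy)-4-methoxyphenyl]-4-ethenyloxolane-3-carboxylate (C3 epimers)
Product: 7 methyl (2S,3S,4S)-2-[3-(benzyloxy)-4-methoxyphenyl]-4-ethenyloxolane-3-carboxylate (ester trans to aryl and to vinyl)
Conditions: NaOMe (cat.), MeOH, rt to 50 °C
Reagents that add atoms: none
Why: base-mediated epimerisation through the ester enolate under thermodynamic control; because aryl (C2) and vinyl (C4) are cis to each other, one C3 configuration places the ester trans to both neighbours and should dominate at equilibrium, which sets C3.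

Step 5
Reactants: 7 methyl (2S,3S,4S)-2-[3-(benzyloxy)-4-methoxyphenyl]-4-ethenyloxolane-3-carboxylate
Product: 8 [(2S,3R,4S)-2-[3-(benzyloxy)-4-methoxyphenyl]-4-ethenyloxolan-3-yl]methanol
Conditions: LiAlH4, THF, 0 °C; aqueous NaOH work-up
Reagents that add atoms: none
Why: hydride reduction of the ester to the primary alcohol, leaving alkene, benzyl ether and cyclic ether untouched; C3 is no longer epimerisable from here on.

Step 6
Reactants: 8 [(2S,3R,4S)-2-[3-(benzyloxy)-4-methoxyphenyl]-4-ethenyloxolan-3-yl]methanol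
Product: 9 tert-butyl{[(2S,3R,4S)-2-[3-(benzyloxy)-4-methoxyphenyl]-4-ethenyloxolan-3-yl]methoxy}dimethylsilane
Conditions: TBSCl, imidazole, DMF, rt
Reagents that add atoms: tert-butyldimethylsilyl chloride (TBSCl), CC(C)(C)[Si](C)(C)Cl
Why: standard silylation of an unhindered primary alcohol, which masks the hydroxyl through the ozonolysis, organomagnesium and oxidation steps.

Step 7
Reactants: 9 tert-butyl{[(2S,3R,4S)-2-[3-(benzyloxy)-4-methoxyphenyl]-4-ethenyloxolan-3-yl]methoxy}dimethylsilane
Product: 11 (3S,4R,5S)-5-[3-(benzyloxy)-4-methoxyphenyl]-4-({[tert-butyl(dimethyl)silyl]oxy}methyl)oxolane-3-carbaldehyde, via secondary ozonide 10 (not isolated)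
Conditions: O3, CH2Cl2, −78 °C (Sudan Red 7B end-point); then PPh3, −78 °C to rt
Reagents that add atoms: ozone, [O-][O+]=O
Why: ozonolysis of the monosubstituted alkene, which reacts far faster than the dialkoxyarene or the benzyl ether when ozone is dosed to an indicator end-point, followed by reductive cleavage of the ozonide; C4 becomes α to CHO but already sits trans to C3.

Step 8
Reactants: 11 (3S,4R,5S)-5-[3-(benzyloxy)-4-methoxyphenyl]-4-({[tert-butyl(dimethyl)silyl]oxy}methyl)oxolane-3-carbaldehyde; 12 2-(benzyloxy)-4-bromo-1-methoxybenzene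
Product: 14 [3-(benzyloxy)-4-methoxyphenyl][(3S,4R,5S)-5-[3-(benzyloxy)-4-methoxyphenyl]-4-({[tert-butyl(dimethyl)silyl]oxy}methyl)oxolan-3-yl]methanol (mixture of carbinol epimers), via arylmagnesium bromide 13 (not isolated)
Conditions: 12, Mg, I2 (cat.), THF, reflux; then 11, THF, −78 to 0 °C; aq. NH4Cl
Reagents that add atoms: none
Why: Grignard addition to the aldehyde, with low temperature favouring addition over α-deprotonation; the carbinol configuration is irrelevant because the centre is oxidised in the next step.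

Step 9
Reactants: 14 [3-(benzyloxy)-4-methoxyphenyl][(3S,4R,5S)-5-[3-(benzyloxy)-4-methoxyphenyl]-4-({[tert-butyl(dimethyl)silyl]oxy}methyl)oxolan-3-yl]methanol
Product: 15 [3-(benzyloxy)-4-methoxyphenyl][(3S,4R,5S)-5-[3-(benzyloxy)-4-methoxyphenyl]-4-({[tert-butyl(dimethyl)silyl]oxy}methyl)oxolan-3-yl]methanone
Conditions: Dess–Martin periodinane, pyridine, CH2Cl2, 0 °C to rt
Reagents that add atoms: none
Why: Dess–Martin oxidation of the secondary benzylic alcohol under buffered conditions converges both carbinol epimers on one ketone; C4, now α to the ketone, already holds the trans,trans position favoured at equilibrium, so enolisation along the way cannot cost configuration permanently.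

Step 10
Reactants: 15 [3-(benzyloxy)-4-methoxyphenyl][(3S,4R,5S)-5-[3-(benzyloxy)-4-methoxyphenyl]-4-({[tert-butyl(dimethyl)silyl]oxy}methyl)oxolan-3-yl]methanone
Product: 16 [3-(benzyloxy)-4-methoxyphenyl][(3S,4R,5S)-5-[3-(benzyloxy)-4-methoxyphenyl]-4-(hydroxymethyl)oxolan-3-yl]methanone
Conditions: HF·pyridine, pyridine, THF, 0 °C to rt
Reagents that add atoms: none
Why: fluoride-mediated cleavage of the primary silyl ether under buffered, non-basic conditions, which avoids enolate chemistry of the β-alkoxy ketone and leaves the benzyl ethers in place.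

Step 11
Reactants: 16 [3-(benzyloxy)-4-methoxyphenyl][(3S,4R,5S)-5-[3-(benzyloxy)-4-methoxyphenyl]-4-(hydroxymethyl)oxolan-3-yl]methanone
Product: 17 [(3S,4R,5S)-5-(3-hydroxy-4-methoxyphenyl)-4-(hydroxymethyl)oxolan-3-yl](3-hydroxy-4-methoxyphenyl)methanone
Conditions: H2 (1 atm), 10 % Pd/C, EtOAc, rt, stopped after uptake of 2 equiv
Reagents that add atoms: none
Why: catalytic hydrogenolysis of the two aryl benzyl ethers, which under neutral conditions should cleave faster than the dialkyl benzylic C–O bond of the ring and faster than the electron-rich aryl ketone is reduced.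

## Compound list

1 | 3-(benzyloxy)-4-methoxybenzaldehyde | O=Cc1ccc(OC)c(OCc2ccccc2)c1 | starting material
2 | dimethyl malonate | COC(=O)CC(=O)OC | starting material
3 | dimethyl 2-[3-(benzyloxy)-4-methoxybenzylidene]malonate | COC(=O)C(=Cc1ccc(OC)c(OCc2ccccc2)c1)C(=O)OC | intermediate
4 | racemic 2-vinyloxirane | C=CC1CO1 | starting material
5 | dimethyl (2R,4S)-2-[3-(benzyloxy)-4-methoxyphenyl]-4-ethenyloxolane-3,3-dicarboxylate | C=C[C@@H]1CO[C@H](c2ccc(OC)c(OCc3ccccc3)c2)C1(C(=O)OC)C(=O)OC | intermediate
6 | methyl (2S,4S)-2-[3-(benzyloxy)-4-methoxyphenyl]-4-ethenyloxolane-3-carboxylate, C3 epimers | C=C[C@@H]1CO[C@H](c2ccc(OC)c(OCc3ccccc3)c2)C1C(=O)OC | intermediate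
7 | methyl (2S,3S,4S)-2-[3-(benzyloxy)-4-methoxyphenyl]-4-ethenyloxolane-3-carboxylate | C=C[C@@H]1CO[C@H](c2ccc(OC)c(OCc3ccccc3)c2)[C@H]1C(=O)OC | intermediate
8 | [(2S,3R,4S)-2-[3-(benzyloxy)-4-methoxyphenyl]-4-ethenyloxolan-3-yl]methanol | C=C[C@@H]1CO[C@H](c2ccc(OC)c(OCc3ccccc3)c2)[C@H]1CO | intermediate
9 | tert-butyl{[(2S,3R,4S)-2-[3-(benzyloxy)-4-methoxyphenyl]-4-ethenyloxolan-3-yl]methoxy}dimethylsilane | C=C[C@@H]1CO[C@H](c2ccc(OC)c(OCc3ccccc3)c2)[C@H]1CO[Si](C)(C)C(C)(C)C | intermediate
10 | secondary ozonide of 9 (3-substituted 1,2,4-trioxolane, trioxolane carbon undefined) | O1OCOC1[C@@H]1CO[C@H](c2ccc(OC)c(OCc3ccccc3)c2)[C@H]1CO[Si](C)(C)C(C)(C)C | intermediate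
11 | (3S,4R,5S)-5-[3-(benzyloxy)-4-methoxyphenyl]-4-({[tert-butyl(dimethyl)silyl]oxy}methyl)oxolane-3-carbaldehyde | O=C[C@@H]1CO[C@H](c2ccc(OC)c(OCc3ccccc3)c2)[C@H]1CO[Si](C)(C)C(C)(C)C | intermediate
12 | 2-(benzyloxy)-4-bromo-1-methoxybenzene | COc1ccc(Br)cc1OCc1ccccc1 | starting material
13 | [3-(benzyloxy)-4-methoxyphenyl]magnesium bromide | COc1ccc([Mg]Br)cc1OCc1ccccc1 | intermediate
14 | [3-(benzyloxy)-4-methoxyphenyl][(3S,4R,5S)-5-[3-(benzyloxy)-4-methoxyphenyl]-4-({[tert-butyl(dimethyl)silyl]oxy}methyl)oxolan-3-yl]methanol, carbinol epimers | OC(c1ccc(OC)c(OCc2ccccc2)c1)[C@@H]1CO[C@H](c2ccc(OC)c(OCc3ccccc3)c2)[C@H]1CO[Si](C)(C)C(C)(C)C | intermediate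
15 | [3-(benzyloxy)-4-methoxyphenyl][(3S,4R,5S)-5-[3-(benzyloxy)-4-methoxyphenyl]-4-({[tert-butyl(dimethyl)silyl]oxy}methyl)oxolan-3-yl]methanone | O=C(c1ccc(OC)c(OCc2ccccc2)c1)[C@@H]1CO[C@H](c2ccc(OC)c(OCc3ccccc3)c2)[C@H]1CO[Si](C)(C)C(C)(C)C | intermediate
16 | [3-(benzyloxy)-4-methoxyphenyl][(3S,4R,5S)-5-[3-(benzyloxy)-4-methoxyphenyl]-4-(hydroxymethyl)oxolan-3-yl]methanone | O=C(c1ccc(OC)c(OCc2ccccc2)c1)[C@@H]1CO[C@H](c2ccc(OC)c(OCc3ccccc3)c2)[C@H]1CO | intermediate
17 | [(3S,4R,5S)-5-(3-hydroxy-4-methoxyphenyl)-4-(hydroxymethyl)oxolan-3-yl](3-hydroxy-4-methoxyphenyl)methanone (CNP0234761.1) | COc1ccc(C(=O)[C@@H]2CO[C@H](c3ccc(OC)c(O)c3)[C@H]2CO)cc1O | target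

## Step count and risks

Total step count: 11. Longest linear sequence: 11 steps (1 → 17); 12 enters at step 8 without prior steps.

Steps most likely to fail:

1. Step 2. The oxa-Michael equilibrium with the electron-rich, weakly electrophilic arylidene diester may lie so far back that the zwitterion is lost to oligomerisation or isomerisation of the epoxide. The ligand control at C4 may also be relayed incompletely to C2 (poor cis/trans selection in ring closure). The fallback sets out from 1 (with 4 as before) and returns to the route at 6. Knoevenagel condensation of 1 with Meldrum's acid (2,2-dimethyl-1,3-dioxane-4,6-dione, purchased; water, 75 °C) should give 5-[3-(benzyloxy)-4-methoxybenzylidene]-2,2-dimethyl-1,3-dioxane-4,6-dione F1, a far stronger Michael acceptor. The same Pd/ligand cycloaddition with 4 (ligand of the required handedness) should then give the spiro adduct (1R,4S)-1-[3-(benzyloxy)-4-methoxyphenyl]-4-ethenyl-8,8-dimethyl-2,7,9-trioxaspiro[4.5]decane-6,10-dione F2, a rigid compound that should lend itself to stereochemical upgrading by recrystallisation. NaOMe in MeOH opens the dioxanedione with loss of acetone and gives, after acidification, the malonic half-ester (2R,4S)-2-[3-(benzyloxy)-4-methoxyphenyl]-4-ethenyl-3-(methoxycarbonyl)oxolane-3-carboxylic acid F3 (C3 undefined). This decarboxylates on warming in toluene/pyridine at about 100 °C to 6, and step 4 follows.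

2. Step 3. At 150 °C the ester enolate generated next to the ring oxygen may expel O1 (ring opening by β-elimination) and the liberated alkoxide may lactonise, or demethylation of the hindered diester may stall. The fallback sets out from 5 and returns at 6. Mono-saponification (KOH, 1.1 equiv, MeOH/H2O, rt to 50 °C) should hydrolyse the less hindered ester, the one trans to aryl and vinyl, and give after acidification (2R,3R,4S)-2-[3-(benzyloxy)-4-methoxyphenyl]-4-ethenyl-3-(methoxycarbonyl)oxolane-3-carboxylic acid F4. Neutral thermal decarboxylation (toluene/pyridine, 100–110 °C), which passes through the enol and not through a free enolate at high temperature, then gives 6.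

3. Step 11. While the benzyl ethers are cleaved, the aryl ketone may be hydrogenated to the benzylic alcohol and further to the methylene compound. The fallback sets out from 14 and returns at 17, so that the ketone never meets hydrogen. Hydrogenolysis of 14 (H2, Pd/C, EtOAc) at the carbinol stage should give (3-hydroxy-4-methoxyphenyl)[(3S,4R,5S)-4-({[tert-butyl(dimethyl)silyl]oxy}methyl)-5-(3-hydroxy-4-methoxyphenyl)oxolan-3-yl]methanol F5. TBSCl/imidazole (2.2 equiv, DMF, 0 °C) should silylate the two phenols in preference to the hindered secondary alcohol and give the tris-silyl carbinol {3-[(tert-butyldimethylsilyl)oxy]-4-methoxyphenyl}[(3S,4R,5S)-5-{3-[(tert-butyldimethylsilyl)oxy]-4-methoxyphenyl}-4-({[tert-butyl(dimethyl)silyl]oxy}methyl)oxolan-3-yl]methanol F6. Dess–Martin oxidation gives the corresponding tris-silyl ketone {3-[(tert-butyldimethylsilyl)oxy]-4-methoxyphenyl}[(3S,4R,5S)-5-{3-[(tert-butyldimethylsilyl)oxy]-4-methoxyphenyl}-4-({[tert-butyl(dimethyl)silyl]oxy}methyl)oxolan-3-yl]methanone F7. TBAF/AcOH (THF, 0 °C to rt) then removes all three silyl groups to give 17.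

## Further compounds

F1 | step 2 | 5-[3-(benzyloxy)-4-methoxybenzylidene]-2,2-dimethyl-1,3-dioxane-4,6-dione | CC1(C)OC(=O)C(=Cc2ccc(OC)c(OCc3ccccc3)c2)C(=O)O1
F2 | step 2 | (1R,4S)-1-[3-(benzyloxy)-4-methoxyphenyl]-4-ethenyl-8,8-dimethyl-2,7,9-trioxaspiro[4.5]decane-6,10-dione | C=C[C@@H]1CO[C@H](c2ccc(OC)c(OCc3ccccc3)c2)C12C(=O)OC(C)(C)OC2=O
F3 | step 2 | (2R,4S)-2-[3-(benzyloxy)-4-methoxyphenyl]-4-ethenyl-3-(methoxycarbonyl)oxolane-3-carboxylic acid, C3 undefined | C=C[C@@H]1CO[C@H](c2ccc(OC)c(OCc3ccccc3)c2)C1(C(=O)O)C(=O)OC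
F4 | step 3 | (2R,3R,4S)-2-[3-(benzyloxy)-4-methoxyphenyl]-4-ethenyl-3-(methoxycarbonyl)oxolane-3-carboxylic acid | C=C[C@@H]1CO[C@H](c2ccc(OC)c(OCc3ccccc3)c2)[C@@]1(C(=O)OC)C(=O)O
F5 | step 11 | (3-hydroxy-4-methoxyphenyl)[(3S,4R,5S)-4-({[tert-butyl(dimethyl)silyl]oxy}methyl)-5-(3-hydroxy-4-methoxyphenyl)oxolan-3-yl]methanol, carbinol epimers | OC(c1ccc(OC)c(O)c1)[C@@H]1CO[C@H](c2ccc(OC)c(O)c2)[C@H]1CO[Si](C)(C)C(C)(C)C
F6 | step 11 | {3-[(tert-butyldimethylsilyl)oxy]-4-methoxyphenyl}[(3S,4R,5S)-5-{3-[(tert-butyldimethylsilyl)oxy]-4-methoxyphenyl}-4-({[tert-butyl(dimethyl)silyl]oxy}methyl)oxolan-3-yl]methanol, carbinol epimers | OC(c1ccc(OC)c(O[Si](C)(C)C(C)(C)C)c1)[C@@H]1CO[C@H](c2ccc(OC)c(O[Si](C)(C)C(C)(C)C)c2)[C@H]1CO[Si](C)(C)C(C)(C)C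
F7 | step 11 | {3-[(tert-butyldimethylsilyl)oxy]-4-methoxyphenyl}[(3S,4R,5S)-5-{3-[(tert-butyldimethylsilyl)oxy]-4-methoxyphenyl}-4-({[tert-butyl(dimethyl)silyl]oxy}methyl)oxolan-3-yl]methanone | O=C(c1ccc(OC)c(O[Si](C)(C)C(C)(C)C)c1)[C@@H]1CO[C@H](c2ccc(OC)c(O[Si](C)(C)C(C)(C)C)c2)[C@H]1CO[Si](C)(C)C(C)(C)C
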